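**Retrosynthetic overview**

1. The target ⇐ 15 (loss of one aryl acetate and one aryl silyl ether) ⇐ C3′–C7 bond by aromatic Claisen ([3,3]) rearrangement of cardamonin 4′-O-allyl ether 13, which passes the C5 configuration on to C7.
2. 13 ⇐ Mitsunobu inversion at C5 of anti-diol 11 with purchased cardamonin; C5 of 11 ⇐ hydroxyl-directed 1,3-anti reduction of β-hydroxy enone 10.
3. Key bond C4–C5 of 10 ⇐ nickel-catalysed electroreductive (sacrificial-anode electrolysis) acylative opening of epoxide 5 with cinnamoyl chloride 7.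
4. 5 ⇐ (R)-epichlorohydrin (the only purchased stereocentre) + a benzylic Grignard reagent; 7 ⇐ 4-acetoxycinnamic acid.
5. Rings: the three benzene rings and the chalcone are bought; the only ring made is the oxirane of 5 (step 1), opened again in step 3.

Assumption: 1, 2, 6 and 12 are taken as catalogue compounds. The heptanoid chain is numbered C1 (CH2 next to the silyloxyphenyl ring) to C7 (diarylmethine), positions of chalcone ring A are primed, and TBSO = tert-butyldimethylsilyloxy.

**Route**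

Step 1
Reactants: 1 (R)-epichlorohydrin; 2 4-(tert-butyldimethylsilyloxy)benzyl chloride
Product: 5 (2R)-2-{2-[4-(tert-butyldimethylsilyloxy)phenyl]ethyl}oxirane, via benzylic Grignard reagent 3 (not isolated), via chloromagnesium chlorohydrin alkoxide 4 (not isolated)
Conditions: 2, Mg, THF, 0 °C; then 1, CuI (5 mol %), −40 → 0 °C; then KOt-Bu, 0 → 20 °C
Reagents that add atoms: none
Why: Copper-catalysed Grignard opening of the epoxide CH2 (SN2, the stereocentre is not touched) and then Williamson-type ring closure of alkoxide 4 onto CH2Cl give the terminal epoxide with the purchased C–O stereocentre unchanged (R).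

Step 2
Reactants: 6 (E)-4-acetoxycinnamic acid
Product: 7 (E)-4-acetoxycinnamoyl chloride
Conditions: (COCl)2, DMF (cat.), CH2Cl2, 0 → 20 °C
Reagents that add atoms: oxalyl chloride, ClC(=O)C(Cl)=O
Why: DMF-catalysed (Vilsmeier-type) acyl chloride formation activates the acid under conditions that leave the aryl acetate and the E alkene alone.

Step 3
Reactants: 5 (2R)-2-{2-[4-(TBSO)phenyl]ethyl}oxirane; 7 (E)-4-acetoxycinnamoyl chloride
Product: 10 (3R,6E)-7-(4-acetoxyphenyl)-3-hydroxy-1-[4-(TBSO)phenyl]hept-6-en-5-one, via iodo silyl ether 8 (not isolated), via silyl-protected ketone 9 (not isolated)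
Conditions: 5, Me3SiCl, NaI (returned on coupling), MeCN, 0 °C; then 7 (slow addition), NiBr2(MeOCH2CH2OMe) (10 mol %), 4,4′-di-tert-butyl-2,2′-bipyridine (12 mol %), n-Bu4NBF4, MeCN/DMA, undivided cell, Zn anode, Ni-foam cathode, 5 mA cm⁻², 2.2 F mol⁻¹, 20 °C; then aq citric acid
Reagents that add atoms: none
Why: Proposed new method: nickel-catalysed electroreductive acylative ring-opening of a terminal epoxide (a redox surrogate for an acetate aldol) — Me3SiI made in the flask opens 5 only at CH2 to primary iodide 8, cathodically formed zerovalent nickel–bipyridine inserts into the C–Cl bond of 7, the resulting acylnickel (divalent) captures the primary β-silyloxyalkyl radical released from 8 by halogen abstraction, and reductive elimination from trivalent nickel forges C4–C5 while the zinc anode supplies the electrons; C3 is never a radical or carbanion centre, so the purchased configuration is kept, and without a triplet sensitiser the enone stays E; the closest known reactions are the nickel-catalysed reductive (Zn, Mn or cathode) ketone synthesis from alkyl iodides and acid chlorides and the nickel/iodide cross-electrophile coupling of epoxides with aryl halides.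

Step 4
Reactants: 10 (3R,6E)-7-(4-acetoxyphenyl)-3-hydroxy-1-[4-(TBSO)phenyl]hept-6-en-5-one
Product: 11 (3R,5S,6E)-7-(4-acetoxyphenyl)-1-[4-(TBSO)phenyl]hept-6-ene-3,5-diol
Conditions: Me4N[BH(OAc)3], MeCN/AcOH (1:1), −30 °C
Reagents that add atoms: none
Why: Evans–Saksena reduction: the C3 hydroxyl binds boron and hands hydride to the C5 carbonyl through a chair (1,2-reduction only), so the purchased C3 centre sets C5 as S (3,5-anti).

Step 5
Reactants: 11 (3R,5S,6E)-diol; 12 cardamonin
Product: 13 cardamonin 4′-O-[(3R,5R,6E)-7-(4-acetoxyphenyl)-3-hydroxy-1-[4-(TBSO)phenyl]hept-6-en-5-yl] ether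
Conditions: PPh3, DIAD, THF, 0 → 20 °C
Reagents that add atoms: none
Why: Mitsunobu etherification: the free, more acidic 4′-OH of 12 (the 2′-OH is locked in the hydrogen bond to C=O) displaces the allylic C5 oxyphosphonium by SN2 with inversion (5S → 5R), the saturated C3 hydroxyl reacting far more slowly and the acetoxy group keeping the C7 aryl ring too electron-poor for ionisation.

Step 6
Reactants: 13 cardamonin 4′-O-allyl ether
Product: 15 3′-[(3R,5E,7R)-7-(4-acetoxyphenyl)-3-hydroxy-1-[4-(TBSO)phenyl]hept-5-en-7-yl]cardamonin, via ortho-dienone 14 (not isolated)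
Conditions: 1,2-dichlorobenzene, 160 °C, Ar, dark
Reagents that add atoms: none
Why: Aromatic Claisen rearrangement ([3,3]-sigmatropic, chair transition state with the C4 chain equatorial): the allyl unit moves suprafacially from O4′ to C3′, the ortho carbon whose bond to C4′ is held double by the chelated 2′-OH···O=C, so the 5R centre is converted into the 7R centre with an E C5=C6 alkene and dienone 14 enolises to the phenol.

Step 7
Reactants: 15 protected target
Product: 16 target
Conditions: K2CO3 (0.5 equiv), MeOH, 0 → 20 °C; then aq NH4Cl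
Reagents that add atoms: none
Why: Carbonate-catalysed methanolysis (transesterification of the aryl acetate, O-desilylation of the aryl silyl ether) frees both phenols at room temperature without touching the chalcone, the alkene or either stereocentre.

**Compound list**

1 | (R)-epichlorohydrin, (2R)-2-(chloromethyl)oxirane | ClC[C@H]1CO1 | starting material
2 | 4-(tert-butyldimethylsilyloxy)benzyl chloride | ClCc1ccc(O[Si](C)(C)C(C)(C)C)cc1 | starting material
3 | [4-(tert-butyldimethylsilyloxy)benzyl]magnesium chloride | Cl[Mg]Cc1ccc(O[Si](C)(C)C(C)(C)C)cc1 | intermediate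
4 | chloromagnesium (2R)-1-chloro-4-[4-(TBSO)phenyl]butan-2-olate | ClC[C@H](O[Mg]Cl)CCc1ccc(O[Si](C)(C)C(C)(C)C)cc1 | intermediate
5 | (2R)-2-{2-[4-(TBSO)phenyl]ethyl}oxirane | C1[C@H](O1)CCc2ccc(O[Si](C)(C)C(C)(C)C)cc2 | intermediate
6 | (E)-4-acetoxycinnamic acid | CC(=O)Oc1ccc(/C=C/C(=O)O)cc1 | starting material
7 | (E)-4-acetoxycinnamoyl chloride | CC(=O)Oc1ccc(/C=C/C(=O)Cl)cc1 | intermediate
8 | (2R)-1-iodo-2-(trimethylsilyloxy)-4-[4-(TBSO)phenyl]butane | IC[C@H](O[Si](C)(C)C)CCc1ccc(O[Si](C)(C)C(C)(C)C)cc1 | intermediate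
9 | (3R,6E)-7-(4-acetoxyphenyl)-3-(trimethylsilyloxy)-1-[4-(TBSO)phenyl]hept-6-en-5-one | CC(=O)Oc1ccc(/C=C/C(=O)C[C@H](O[Si](C)(C)C)CCc2ccc(O[Si](C)(C)C(C)(C)C)cc2)cc1 | intermediate
10 | (3R,6E)-7-(4-acetoxyphenyl)-3-hydroxy-1-[4-(TBSO)phenyl]hept-6-en-5-one | CC(=O)Oc1ccc(/C=C/C(=O)C[C@H](O)CCc2ccc(O[Si](C)(C)C(C)(C)C)cc2)cc1 | intermediate
11 | (3R,5S,6E)-7-(4-acetoxyphenyl)-1-[4-(TBSO)phenyl]hept-6-ene-3,5-diol (3,5-anti) | CC(=O)Oc1ccc(/C=C/[C@@H](O)C[C@H](O)CCc2ccc(O[Si](C)(C)C(C)(C)C)cc2)cc1 | intermediate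
12 | cardamonin, (E)-1-(2,4-dihydroxy-6-methoxyphenyl)-3-phenylprop-2-en-1-one | COc1cc(O)cc(O)c1C(=O)/C=C/c1ccccc1 | starting material
13 | cardamonin 4′-O-[(3R,5R,6E)-7-(4-acetoxyphenyl)-3-hydroxy-1-[4-(TBSO)phenyl]hept-6-en-5-yl] ether | CC(=O)Oc1ccc(/C=C/[C@H](Oc3cc(O)c(C(=O)/C=C/c4ccccc4)c(OC)c3)C[C@H](O)CCc2ccc(O[Si](C)(C)C(C)(C)C)cc2)cc1 | intermediate
14 | ortho-dienone tautomer of 15 (C4′ ketone, sp3 C3′ bearing H and the heptenyl unit; C3 and C7 arranged as in 15; ring C3′ drawn S as the chair model predicts, lost on enolisation) | COC1=CC(=O)[C@@H]([C@H](/C=C/C[C@H](O)CCc2ccc(O[Si](C)(C)C(C)(C)C)cc2)c3ccc(OC(C)=O)cc3)C(O)=C1C(=O)/C=C/c4ccccc4 | intermediate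
15 | 3′-[(3R,5E,7R)-7-(4-acetoxyphenyl)-3-hydroxy-1-[4-(TBSO)phenyl]hept-5-en-7-yl]cardamonin | COc1cc(O)c([C@H](/C=C/C[C@H](O)CCc2ccc(O[Si](C)(C)C(C)(C)C)cc2)c2ccc(OC(C)=O)cc2)c(O)c1C(=O)/C=C/c1ccccc1 | intermediate
16 | target, (3R,5E,7R) | COc1cc(O)c([C@H](/C=C/C[C@H](O)CCc2ccc(O)cc2)c2ccc(O)cc2)c(O)c1C(=O)/C=C/c1ccccc1 | target

**Step count**

Total steps: 7. Longest linear sequence: 6 (steps 1, 3, 4, 5, 6, 7).

**Three steps most likely to fail**

Step 3 (the proposed new step). Risks: acyl chloride 7 may react with any epoxide not yet converted into 8, the C4 radical may add to the enone instead of being caught by nickel, and the enone may be reduced at the cathode. Fallback with known chemistry (dithiane umpolung), setting out from 5 and coming back at 10: 4-hydroxycinnamaldehyde, propane-1,3-dithiol and BF3·OEt2 give 2-[(E)-2-(4-hydroxyphenyl)ethenyl]-1,3-dithiane F1. Its dianion (n-BuLi, 2.1 equiv, THF, −78 → −20 °C) opens 5 at CH2 to give the dithianyl carbinol F2. Hg(ClO4)2 with CaCO3 in aqueous THF unmasks the ketone to give the β-hydroxy enone phenol F3. Ac2O with K2CO3 in acetone at 0 °C acetylates only the phenol and gives 10.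

Step 5. Risks: the C3 hydroxyl may be activated as well, and the cinnamyl-type oxyphosphonium may react by SN2′ or ionise, which would erode the C5 configuration. Fallback, setting out from 11 and coming back at 13: 1,1′-carbonyldiimidazole in CH2Cl2 closes the diol to the six-membered cyclic carbonate F4 with both C–O bonds retained. Cardamonin 12 with Cs2CO3 in DMF at 70 °C then opens F4 by SN2 at the allylic C5 carbon (inversion), and the alkyl carbonate left on O3 loses CO2 to give 13.

Step 6. Risks: part of the allyl unit may migrate to C5′, some [1,3] product may form through ionisation, and the 2′-hydroxychalcone may suffer at 160 °C. Fallback by copper-mediated anti-SN2′ arylation with a symmetric nucleophile, setting out from 11 (taken to carbonate F4 as above) and coming back at 16: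
- 5-Methoxyresorcinol with MOMCl and i-Pr2NEt gives 1-methoxy-3,5-bis(methoxymethoxy)benzene F5.
- n-BuLi lithiates F5 between the two MOM ethers and CuBr·SMe2 turns it into the arylcopper. This adds to C7 of F4 anti to the departing carbonate oxygen (5S → 7R, E alkene, CO2 lost) to give the diarylmethine F6.
- NBS in CH2Cl2 at −78 °C brominates either of the two equivalent free positions of ring A to give the aryl bromide F7.
- Carbonylative Suzuki–Miyaura coupling (CO, (E)-styrylboronic acid, Pd(OAc)2, P(1-adamantyl)2(n-Bu), K2CO3, toluene, 90 °C) installs the cinnamoyl group to give the protected chalcone F8.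
- K2CO3 in MeOH and then HCl in MeOH remove the acetate, silyl and MOM groups to give 16.

**Further compounds**

F1 | step 3 | 2-[(E)-2-(4-hydroxyphenyl)ethenyl]-1,3-dithiane | Oc1ccc(/C=C/C2SCCCS2)cc1
F2 | step 3 | (2R)-1-{2-[(E)-2-(4-hydroxyphenyl)ethenyl]-1,3-dithian-2-yl}-4-[4-(TBSO)phenyl]butan-2-ol | Oc1ccc(/C=C/C2(C[C@H](O)CCc3ccc(O[Si](C)(C)C(C)(C)C)cc3)SCCCS2)cc1
F3 | step 3 | (3R,6E)-3-hydroxy-7-(4-hydroxyphenyl)-1-[4-(TBSO)phenyl]hept-6-en-5-one | Oc1ccc(/C=C/C(=O)C[C@H](O)CCc2ccc(O[Si](C)(C)C(C)(C)C)cc2)cc1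
F4 | step 5 | 4-[(E)-2-{(4S,6R)-2-oxo-6-[2-(4-(TBSO)phenyl)ethyl]-1,3-dioxan-4-yl}ethenyl]phenyl acetate | CC(=O)Oc1ccc(/C=C/[C@@H]2C[C@@H](CCc3ccc(O[Si](C)(C)C(C)(C)C)cc3)OC(=O)O2)cc1
F5 | step 6 | 1-methoxy-3,5-bis(methoxymethoxy)benzene | COCOc1cc(OC)cc(OCOC)c1
F6 | step 6 | 4-[(1R,2E,5R)-5-hydroxy-1-[4-methoxy-2,6-bis(methoxymethoxy)phenyl]-7-[4-(TBSO)phenyl]hept-2-en-1-yl]phenyl acetate | COCOc1cc(OC)cc(OCOC)c1[C@H](/C=C/C[C@H](O)CCc2ccc(O[Si](C)(C)C(C)(C)C)cc2)c3ccc(OC(C)=O)cc3
F7 | step 6 | 4-[(1R,2E,5R)-1-[3-bromo-4-methoxy-2,6-bis(methoxymethoxy)phenyl]-5-hydroxy-7-[4-(TBSO)phenyl]hept-2-en-1-yl]phenyl acetate | COCOc1cc(OC)c(Br)c(OCOC)c1[C@H](/C=C/C[C@H](O)CCc2ccc(O[Si](C)(C)C(C)(C)C)cc2)c3ccc(OC(C)=O)cc3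
F8 | step 6 | 2′,4′-bis-O-(methoxymethyl) ether of 15 | COCOc1cc(OC)c(C(=O)/C=C/c4ccccc4)c(OCOC)c1[C@H](/C=C/C[C@H](O)CCc2ccc(O[Si](C)(C)C(C)(C)C)cc2)c3ccc(OC(C)=O)cc3
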